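The route rests on cutting the target back to its trans-2,5-disubstituted oxolane core (ring O, C5, C6, C7, C8; chain numbered from the ester carbon C1 to the bromine-bearing C20), whose stereocentres C5 and C8 each carry one carbon arm (C4, C9); C8 and C5 map onto C2 and C5 of 2,5-anhydro-D-mannose. Nitrous acid deamination of D-glucosamine, an all-equatorial 2-amino-2-deoxypyranose used as its hydrochloride, contracts the pyranose to that oxolane in one operation, forming the ring O–C8 bond with inversion and delivering both ring stereocentres. Reduction then gives a C2-symmetric core; ring deoxygenation, arm-by-arm chain growth and a final Sonogashira coupling complete the synthesis.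

Key step: step 1

Remark: D-glucosamine is written without anomeric configuration because both anomers give the same product; compound 5 is C2-symmetric, so the ring carbon that gains the C–O bond in step 1 is counted as C8 and either hydroxymethyl arm may be elaborated first.

Step 1
Reactants: 1 D-glucosamine hydrochloride
Product: 4 2,5-anhydro-D-mannose, via D-glucosamine free amine 2 (not isolated), via glucosamine C2-diazonium chloride 3 (not isolated)
Conditions: NaNO2 (1.5 equiv), H2O, AcOH (cat.), 0 °C to rt; mixed-bed ion-exchange resin; freeze-drying to the crude syrup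
Reagents that add atoms: none
Why: Diazotisation of the free amine 2 by nitrous acid gives the C2 diazonium ion 3, and in the 4C1 chair of the D-gluco series this equatorial leaving group is antiperiplanar to the ring C1–O5 bond, so O5 displaces N2 from the back of C2 in a concerted 1,2-shift while C1 is left as an O-protonated aldehyde that loses a proton (nitrous acid deamination with ring contraction, a Demjanov/semipinacol-type rearrangement). The closest known reaction type is exactly this deaminative contraction of 2-amino-2-deoxy-aldopyranoses to 2,5-anhydro-aldoses. The oxolane (O5, C2, C3, C4, C5 of the sugar) closes by intramolecular invertive substitution at C2 by the ring oxygen, that is by contraction of the six-membered ring and not by an exo or endo cyclisation of an open chain. The one new stereocentre, sugar C2 (C8 of the target), is set by inversion from gluco to manno and is controlled by the C2 configuration of the substrate itself, whereas sugar C5 (C5 of the target) is not touched. The step needs oxygen migration to outrun capture of C2 by water, hydride shifts and migration of the other antiperiplanar ring bond (C3–C4); the equatorial diazonium group rules out the hydride shifts, the intramolecular shift is faster than external attack, and oxygen, with its lone pair and the hydroxy-stabilised cation it leaves at C1, is the better migrating group. Both anomers converge on 4, which is reduced promptly because the free aldehyde dehydrates easily.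

Step 2
Reactants: 4 2,5-anhydro-D-mannose
Product: 5 2,5-anhydro-D-mannitol
Conditions: NaBH4 (1.0 equiv), H2O, 0 °C to rt; acidic ion-exchange resin; MeOH co-evaporation
Reagents that add atoms: none
Why: Borohydride reduction of the aldehyde (present as its hydrate) to the primary alcohol touches no stereocentre and should give the C2-symmetric tetrol, in which the two hydroxymethyl arms are equivalent.

Step 3
Reactants: 5 2,5-anhydro-D-mannitol
Product: 6 2,5-anhydro-1,6-di-O-trityl-D-mannitol
Conditions: TrCl (2.3 equiv), pyridine, DMAP (cat.), rt to 50 °C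
Reagents that add atoms: trityl chloride, ClC(c1ccccc1)(c1ccccc1)c1ccccc1
Why: Tritylation (SN1 etherification via the trityl cation) is selective for the two primary hydroxyls on steric grounds and leaves the ring trans-diol free.

Step 4
Reactants: 6 2,5-anhydro-1,6-di-O-trityl-D-mannitol
Product: 8 2,5-anhydro-3,4-bis-O-[(methylsulfanyl)carbonothioyl]-1,6-di-O-trityl-D-mannitol, via disodium bis-xanthate salt 7 (not isolated)
Conditions: NaH (3 equiv), imidazole (cat.), THF, 0 °C; CS2; then MeI, rt
Reagents that add atoms: carbon disulfide, S=C=S; iodomethane, CI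
Why: Xanthate ester formation (the substrate preparation of the Barton–McCombie reaction): the sodium alkoxides add to CS2 and the dithiocarbonate salt 7 is S-methylated, while trityl ethers cannot migrate under base.

Step 5
Reactants: 8 the bis(S-methyl xanthate)
Product: 9 (2S,5S)-2,5-bis[(trityloxy)methyl]-2,5-dihydrofuran
Conditions: Bu3SnH (3 equiv), AIBN (cat.), toluene, reflux
Reagents that add atoms: none
Why: Radical olefination of a vicinal bis-xanthate (Barton–McCombie-type fragmentation): the ring carbon radical formed from one xanthate expels the neighbouring one by β-scission, so the trans-diol is excised as the ring alkene whatever its relative configuration, and C2 and C5 take no part.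

Step 6
Reactants: 9 (2S,5S)-2,5-bis[(trityloxy)methyl]-2,5-dihydrofuran
Product: 10 (2S,5S)-2,5-bis[(trityloxy)methyl]oxolane
Conditions: H2 (1 atm), Pt/C (5% platinum on carbon), EtOAc, rt
Reagents that add atoms: none
Why: Heterogeneous catalytic hydrogenation of the cis ring alkene creates no stereocentre, and platinum is chosen because it has little tendency to move the double bond onto the stereogenic allylic ether carbons.

Step 7
Reactants: 10 (2S,5S)-2,5-bis[(trityloxy)methyl]oxolane
Product: 11 [(2S,5S)-oxolane-2,5-diyl]dimethanol
Conditions: TsOH·H2O (cat.), MeOH–CH2Cl2, rt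
Reagents that add atoms: none
Why: Acid-catalysed solvolysis (SN1) of the trityl ethers in methanol should free both primary alcohols, the oxolane being inert to these conditions.

Step 8
Reactants: 11 [(2S,5S)-oxolane-2,5-diyl]dimethanol
Product: 12 [(2S,5S)-5-({[tert-butyl(dimethyl)silyl]oxy}methyl)oxolan-2-yl]methanol
Conditions: NaH (1.0 equiv), THF, 0 °C to rt; then TBSCl (1.0 equiv)
Reagents that add atoms: tert-butyldimethylsilyl chloride, CC(C)(C)[Si](C)(C)Cl
Why: Williamson-type O-silylation of the monosodium alkoxide of a symmetrical diol should favour the mono-ether, and because 11 is C2-symmetric either hydroxyl gives the same compound.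

Step 9
Reactants: 12 the mono-silyl alcohol
Product: 13 (2S,5S)-5-({[tert-butyl(dimethyl)silyl]oxy}methyl)oxolane-2-carbaldehyde
Conditions: Dess–Martin periodinane, CH2Cl2, 0 °C to rt; used at once
Reagents that add atoms: none
Why: Dess–Martin oxidation of the primary alcohol runs under near-neutral, non-enolising conditions and should leave the α-alkoxy stereocentre intact.

Step 10
Reactants: 13 the silyloxy aldehyde; 14 (2-carboxyethyl)triphenylphosphonium bromide
Product: 16 (3Z)-4-[(2S,5S)-5-({[tert-butyl(dimethyl)silyl]oxy}methyl)oxolan-2-yl]but-3-enoic acid, via sodium carboxylate ylide 15 (not isolated)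
Conditions: 14 (1.6 equiv), NaN(SiMe3)2 (3.2 equiv), THF, −78 to 0 °C; then 13, −78 °C to rt; 1 M HCl to pH 3
Reagents that add atoms: none
Why: Wittig olefination with the non-stabilised carboxylate ylide 15 at low temperature adds C3 to C1 of the chain, and the alkene geometry (expected Z) does not matter because the double bond is hydrogenated next.

Step 11
Reactants: 16 the butenoic acid
Product: 17 4-[(2R,5S)-5-({[tert-butyl(dimethyl)silyl]oxy}methyl)oxolan-2-yl]butanoic acid
Conditions: H2 (1 atm), Pt/C (5% platinum on carbon), EtOAc, rt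
Reagents that add atoms: none
Why: Catalytic hydrogenation of the disubstituted alkene over platinum limits hydrogenolysis of the allylic ring C–O bond, and any loss of the silyl ether would be harmless since step 12 removes it.

Step 12
Reactants: 17 the silyloxy acid
Product: 18 methyl 4-[(2R,5S)-5-(hydroxymethyl)oxolan-2-yl]butanoate
Conditions: HCl (1.25 M in MeOH), rt
Reagents that add atoms: methanol, CO
Why: Fischer esterification and acid-catalysed methanolysis of the primary silyl ether proceed in the same medium, so the hydroxy ester should form in one operation.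

Step 13
Reactants: 18 the hydroxy ester
Product: 19 methyl 4-[(2R,5S)-5-formyloxolan-2-yl]butanoate
Conditions: Dess–Martin periodinane, CH2Cl2, 0 °C to rt; used at once
Reagents that add atoms: none
Why: Dess–Martin oxidation of the primary alcohol is neutral enough to spare the ester and the α-alkoxy stereocentre (C8).

Step 14
Reactants: 19 the formyl ester; 20 dimethyl (1-diazo-2-oxopropyl)phosphonate
Product: 22 methyl 4-[(2R,5S)-5-ethynyloxolan-2-yl]butanoate, via dimethyl (diazomethyl)phosphonate 21 (not isolated)
Conditions: 20 (1.3 equiv), K2CO3 (2 equiv), MeOH, 0 °C to rt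
Reagents that add atoms: none
Why: Ohira–Bestmann variant of the Seyferth–Gilbert homologation: methanolysis of 20 gives 21, whose anion olefinates the aldehyde and, after loss of N2 and a 1,2-hydride shift, gives the terminal alkyne (C10), under conditions mild enough for the α-alkoxy centre and degenerate towards the methyl ester.

Step 15
Reactants: 23 non-8-yn-1-ol
Product: 24 non-8-ynal
Conditions: Dess–Martin periodinane, CH2Cl2, 0 °C to rt
Reagents that add atoms: none
Why: Dess–Martin oxidation of a primary alcohol stops at the aldehyde and leaves the terminal alkyne alone.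

Step 16
Reactants: 24 non-8-ynal; 25 (bromomethyl)triphenylphosphonium bromide
Product: 27 (1Z)-1-bromodec-1-en-9-yne, via (bromomethylidene)triphenylphosphorane 26 (not isolated)
Conditions: 25 (1.3 equiv), KOtBu (1.25 equiv), THF, −78 °C; then 24, −78 °C to rt
Reagents that add atoms: none
Why: Wittig bromomethylenation with the non-stabilised ylide 26 (the bromo counterpart of the Stork–Zhao olefination) should favour the Z-bromoalkene through kinetic formation of the cis-oxaphosphetane at low temperature.

Step 17
Reactants: 27 (1Z)-1-bromodec-1-en-9-yne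
Product: 29 (1Z,9E)-1-bromo-10-iododeca-1,9-diene, via alkenylzirconocene chloride 28 (not isolated)
Conditions: Cp2Zr(H)Cl (1.3 equiv), THF, rt, dark; then I2, 0 °C
Reagents that add atoms: iodine, II
Why: Hydrozirconation of the terminal alkyne is syn and puts zirconium on the terminal carbon, and iodinolysis of the alkenyl–zirconium bond with retention should give the E-iodoalkene while the Z-bromoalkene is a spectator.

Step 18
Reactants: 22 methyl 4-[(2R,5S)-5-ethynyloxolan-2-yl]butanoate; 29 (1Z,9E)-1-bromo-10-iododeca-1,9-diene
Product: 30 methyl 4-[(2R,5S)-5-[(3E,11Z)-12-bromododeca-3,11-dien-1-yn-1-yl]oxolan-2-yl]butanoate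
Conditions: PdCl2(PPh3)2 (5 mol %), CuI (10 mol %), Et3N, THF, rt, degassed
Reagents that add atoms: none
Why: Sonogashira coupling: zerovalent palladium inserts into the alkenyl C–I bond much faster than into the alkenyl C–Br bond at room temperature, so the copper acetylide of 22 should couple at C11 with retention of the E geometry and leave the Z-bromoalkene and C8 untouched.

Compound list
1 | D-glucosamine hydrochloride | OC[C@H]1OC(O)[C@H](N)[C@@H](O)[C@@H]1O.Cl | starting material
2 | D-glucosamine (2-amino-2-deoxy-D-glucopyranose, free amine, anomeric mixture) | OC[C@H]1OC(O)[C@H](N)[C@@H](O)[C@@H]1O | intermediate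
3 | 2-deoxy-D-glucopyranose-2-diazonium chloride | OC[C@H]1OC(O)[C@H]([N+]#N)[C@@H](O)[C@@H]1O.[Cl-] | intermediate
4 | 2,5-anhydro-D-mannose, (2S,3S,4S,5R)-3,4-dihydroxy-5-(hydroxymethyl)oxolane-2-carbaldehyde | O=C[C@H]1O[C@H](CO)[C@@H](O)[C@@H]1O | intermediate
5 | 2,5-anhydro-D-mannitol, (2R,3S,4S,5R)-2,5-bis(hydroxymethyl)oxolane-3,4-diol | OC[C@H]1O[C@H](CO)[C@@H](O)[C@@H]1O | intermediate
6 | 2,5-anhydro-1,6-di-O-trityl-D-mannitol | C(c1ccccc1)(c1ccccc1)(c1ccccc1)OC[C@H]1O[C@H](COC(c2ccccc2)(c2ccccc2)c2ccccc2)[C@@H](O)[C@@H]1O | intermediate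
7 | disodium 3,4-bis-O-(dithiocarboxylato) derivative of 6 (bis-xanthate salt) | C(c1ccccc1)(c1ccccc1)(c1ccccc1)OC[C@H]1O[C@H](COC(c2ccccc2)(c2ccccc2)c2ccccc2)[C@@H](OC(=S)[S-])[C@@H]1OC(=S)[S-].[Na+].[Na+] | intermediate
8 | 2,5-anhydro-3,4-bis-O-[(methylsulfanyl)carbonothioyl]-1,6-di-O-trityl-D-mannitol | C(c1ccccc1)(c1ccccc1)(c1ccccc1)OC[C@H]1O[C@H](COC(c2ccccc2)(c2ccccc2)c2ccccc2)[C@@H](OC(=S)SC)[C@@H]1OC(=S)SC | intermediate
9 | (2S,5S)-2,5-bis[(trityloxy)methyl]-2,5-dihydrofuran | C(c1ccccc1)(c1ccccc1)(c1ccccc1)OC[C@H]1O[C@H](COC(c2ccccc2)(c2ccccc2)c2ccccc2)C=C1 | intermediate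
10 | (2S,5S)-2,5-bis[(trityloxy)methyl]oxolane | C(c1ccccc1)(c1ccccc1)(c1ccccc1)OC[C@H]1O[C@H](COC(c2ccccc2)(c2ccccc2)c2ccccc2)CC1 | intermediate
11 | [(2S,5S)-oxolane-2,5-diyl]dimethanol (trans, C2-symmetric) | OC[C@H]1O[C@H](CO)CC1 | intermediate
12 | [(2S,5S)-5-({[tert-butyl(dimethyl)silyl]oxy}methyl)oxolan-2-yl]methanol | OC[C@@H]1CC[C@@H](CO[Si](C)(C)C(C)(C)C)O1 | intermediate
13 | (2S,5S)-5-({[tert-butyl(dimethyl)silyl]oxy}methyl)oxolane-2-carbaldehyde | O=C[C@@H]1CC[C@@H](CO[Si](C)(C)C(C)(C)C)O1 | intermediate
14 | (2-carboxyethyl)triphenylphosphonium bromide | OC(=O)CC[P+](c1ccccc1)(c1ccccc1)c1ccccc1.[Br-] | starting material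
15 | sodium 3-(triphenylphosphoranylidene)propanoate (ylide) | [Na+].[O-]C(=O)CC=P(c1ccccc1)(c1ccccc1)c1ccccc1 | intermediate
16 | (3Z)-4-[(2S,5S)-5-({[tert-butyl(dimethyl)silyl]oxy}methyl)oxolan-2-yl]but-3-enoic acid | OC(=O)C/C=C\[C@@H]1CC[C@@H](CO[Si](C)(C)C(C)(C)C)O1 | intermediate
17 | 4-[(2R,5S)-5-({[tert-butyl(dimethyl)silyl]oxy}methyl)oxolan-2-yl]butanoic acid | OC(=O)CCC[C@@H]1CC[C@@H](CO[Si](C)(C)C(C)(C)C)O1 | intermediate
18 | methyl 4-[(2R,5S)-5-(hydroxymethyl)oxolan-2-yl]butanoate | COC(=O)CCC[C@@H]1CC[C@@H](CO)O1 | intermediate
19 | methyl 4-[(2R,5S)-5-formyloxolan-2-yl]butanoate | COC(=O)CCC[C@@H]1CC[C@@H](C=O)O1 | intermediate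
20 | dimethyl (1-diazo-2-oxopropyl)phosphonate | COP(=O)(OC)C(=[N+]=[N-])C(C)=O | starting material
21 | dimethyl (diazomethyl)phosphonate | COP(=O)(OC)C=[N+]=[N-] | intermediate
22 | methyl 4-[(2R,5S)-5-ethynyloxolan-2-yl]butanoate | COC(=O)CCC[C@@H]1CC[C@@H](C#C)O1 | intermediate
23 | non-8-yn-1-ol | OCCCCCCCC#C | starting material
24 | non-8-ynal | O=CCCCCCCC#C | intermediate
25 | (bromomethyl)triphenylphosphonium bromide | BrC[P+](c1ccccc1)(c1ccccc1)c1ccccc1.[Br-] | starting material
26 | (bromomethylidene)triphenylphosphorane (ylide) | BrC=P(c1ccccc1)(c1ccccc1)c1ccccc1 | intermediate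
27 | (1Z)-1-bromodec-1-en-9-yne | Br/C=C\CCCCCCC#C | intermediate
28 | chlorobis(cyclopentadienyl)[(1E,9Z)-10-bromodeca-1,9-dien-1-yl]zirconium | Cl[Zr](/C=C/CCCCCC/C=C\Br)(C1C=CC=C1)C1C=CC=C1 | intermediate
29 | (1Z,9E)-1-bromo-10-iododeca-1,9-diene | Br/C=C\CCCCCC/C=C/I | intermediate
30 | methyl 4-[(2R,5S)-5-[(3E,11Z)-12-bromododeca-3,11-dien-1-yn-1-yl]oxolan-2-yl]butanoate | COC(=O)CCC[C@@H]1CC[C@@H](C#C/C=C/CCCCCC/C=C\Br)O1 | target

Total step count: 18. Longest linear sequence: 15 steps (steps 1 to 14 and step 18, from compound 1); the diene 29 is made in 3 steps (15 to 17) from compound 23.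

Steps most likely to fail

1. Step 10. The carboxylate ylide 15 may fragment by loss of triphenylphosphine before it olefinates, and the basic medium may enolise the α-alkoxy aldehyde 13 and erode the stereocentre that becomes C5. The fallback sets out from compound 12 and comes back at compound 18. The alcohol would be converted by Appel-type iodination (I2, PPh3, imidazole, CH2Cl2) into tert-butyl{[(2S,5S)-5-(iodomethyl)oxolan-2-yl]methoxy}dimethylsilane F1. The primary radical from this iodide would then be added to methyl acrylate in a Giese reaction (Bu3SnH, AIBN, excess acrylate, toluene, 80 °C) to give methyl 4-[(2R,5S)-5-({[tert-butyl(dimethyl)silyl]oxy}methyl)oxolan-2-yl]butanoate F2. Methanolysis of the silyl ether (HCl in MeOH) would give 18. This replaces ionic olefination by radical conjugate addition, needs no aldehyde next to the stereocentre and bypasses steps 9 to 12.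

2. Step 16. Kinetic cis selectivity in oxaphosphetane formation may be incomplete and the bromoalkene may isomerise, so that the E-bromoalkene is carried on as a geometric impurity that is hard to remove. The fallback sets out from compound 23 and comes back at compound 29. The alkyne terminus would be brominated (NBS, AgNO3 cat., acetone) to 9-bromonon-8-yn-1-ol F3. cis-Reduction with diimide (2-nitrobenzenesulfonohydrazide, Et3N) would give (8Z)-9-bromonon-8-en-1-ol F4, and Dess–Martin oxidation would give (8Z)-9-bromonon-8-enal F5. Takai olefination (CHI3, CrCl2, THF–dioxane) would then install the E-iodoalkene and give 29. The Z geometry then comes from syn delivery of hydrogen to an alkyne and not from a Wittig reaction.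

3. Step 18. Oxidative addition may not discriminate fully between the alkenyl C–I and C–Br bonds, and copper-mediated oxidative dimerisation of alkyne 22 may compete. The fallback sets out from compounds 22 and 23 and comes back at compound 30. Compound 23 would be hydrozirconated and iodinated (Cp2Zr(H)Cl, 2.2 equiv; then I2) to (8E)-9-iodonon-8-en-1-ol F6, which carries no bromine. Sonogashira coupling with 22 under the conditions of step 18 would give methyl 4-[(2R,5S)-5-[(3E)-11-hydroxyundec-3-en-1-yn-1-yl]oxolan-2-yl]butanoate F7. Dess–Martin oxidation would give methyl 4-[(2R,5S)-5-[(3E)-11-oxoundec-3-en-1-yn-1-yl]oxolan-2-yl]butanoate F8. The Z-bromoalkene would be installed last by the bromomethylenation of step 16 with ylide 26, giving 30.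

Further compounds
F1 | step 10 | tert-butyl{[(2S,5S)-5-(iodomethyl)oxolan-2-yl]methoxy}dimethylsilane | IC[C@@H]1CC[C@@H](CO[Si](C)(C)C(C)(C)C)O1
F2 | step 10 | methyl 4-[(2R,5S)-5-({[tert-butyl(dimethyl)silyl]oxy}methyl)oxolan-2-yl]butanoate | COC(=O)CCC[C@@H]1CC[C@@H](CO[Si](C)(C)C(C)(C)C)O1
F3 | step 16 | 9-bromonon-8-yn-1-ol | OCCCCCCCC#CBr
F4 | step 16 | (8Z)-9-bromonon-8-en-1-ol | OCCCCCCC/C=C\Br
F5 | step 16 | (8Z)-9-bromonon-8-enal | O=CCCCCCC/C=C\Br
F6 | step 18 | (8E)-9-iodonon-8-en-1-ol | OCCCCCCC/C=C/I
F7 | step 18 | methyl 4-[(2R,5S)-5-[(3E)-11-hydroxyundec-3-en-1-yn-1-yl]oxolan-2-yl]butanoate | COC(=O)CCC[C@@H]1CC[C@@H](C#C/C=C/CCCCCCCO)O1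
F8 | step 18 | methyl 4-[(2R,5S)-5-[(3E)-11-oxoundec-3-en-1-yn-1-yl]oxolan-2-yl]butanoate | COC(=O)CCC[C@@H]1CC[C@@H](C#C/C=C/CCCCCCC=O)O1
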